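**Retrosynthetic overview**
- Target 13 ⇐ dihydrobenzofuran diphenol 11 + 2 prenyl bromide: dearomatising gem-diprenylation at the only free ring carbon (last step).
- 11 ⇐ 10 ⇐ 7: the dihydrofuran ring is closed by forming the O1–C2 bond; the ketone-flanked phenol oxygen opens an (S)-epoxide 5-exo with inversion, while the para oxygen is blocked as a silyl ether.
- (S)-Epoxide 9 ⇐ 7: phenol-directed catalytic asymmetric epoxidation of the single prenyl group (new step, sets the only stereocentre).
- 7 ⇐ 5 ⇐ 3 ⇐ 1 + 2: para-O-silylation, mono-C-prenylation, Friedel–Crafts acylation.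
- Ring order: benzene ring bought (phloroglucinol); dihydrofuran ring closed in step 4; carbocycle dearomatised in step 5.

Assumption: the [C@@H] centre of the target reads as (R) and the drawn structure is one tautomer of an enolised triketone. The sense of induction of the new step 4 is not known, so the ligand antipode that leads to 9 is assigned by a test reaction (both antipodes are equally available). Bases, catalysts and solvents are not numbered.

**Step 1**
Reactants: 1 phloroglucinol; 2 3-methylbutanoyl chloride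
Product: 3 3-methyl-1-(2,4,6-trihydroxyphenyl)butan-1-one
Conditions: AlCl3 (3.5 equiv), PhNO2, 0 → 65 °C; aq. HCl work-up
Reagents that add atoms: 3-methylbutanoyl chloride, CC(C)CC(Cl)=O
Why: Friedel–Crafts acylation of the electron-rich triol stops at mono-acylation because the aluminium-chelated aryl ketone deactivates the ring.

**Step 2**
Reactants: 3 3-methyl-1-(2,4,6-trihydroxyphenyl)butan-1-one; 4 1-bromo-3-methylbut-2-ene (prenyl bromide)
Product: 5 3-methyl-1-[2,4,6-trihydroxy-3-(3-methylbut-2-en-1-yl)phenyl]butan-1-one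
Conditions: 4 (0.9 equiv), 10% aq. KOH, 0 °C, 2 h; aq. HCl work-up; unreacted 3 recovered
Reagents that add atoms: prenyl bromide, CC(C)=CCBr
Why: C-alkylation (SN2) of the ambident phenoxide is favoured in water, the two ring CH positions are equivalent so only one mono-prenyl product can form, and a deficit of bromide limits over-alkylation.

**Step 3**
Reactants: 5 3-methyl-1-[2,4,6-trihydroxy-3-(3-methylbut-2-en-1-yl)phenyl]butan-1-one; 6 tert-butyldimethylsilyl chloride
Product: 7 1-[4-(tert-butyldimethylsilyloxy)-2,6-dihydroxy-3-(3-methylbut-2-en-1-yl)phenyl]-3-methylbutan-1-one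
Conditions: TBSCl (1.05 equiv), imidazole (2.2 equiv), CH2Cl2/DMF, −20 → 0 °C
Reagents that add atoms: tert-butyldimethylsilyl chloride, CC(C)(C)[Si](C)(C)Cl
Why: Chemoselective O-silylation of the para hydroxyl, which is the most acidic one and is not hydrogen-bonded to the ketone, leaves the ketone-flanked hydroxyl as the only free oxygen next to the prenyl group.

**Step 4**
Reactants: 7 1-[4-(tert-butyldimethylsilyloxy)-2,6-dihydroxy-3-(3-methylbut-2-en-1-yl)phenyl]-3-methylbutan-1-one; 8 cumene hydroperoxide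
Product: 10 1-[(2R)-4-(tert-butyldimethylsilyloxy)-6-hydroxy-2-(2-hydroxypropan-2-yl)-2,3-dihydro-1-benzofuran-7-yl]-3-methylbutan-1-one, via (S)-epoxy phenol 9 (not isolated)
Conditions: Hf(OtBu)4 (10 mol%), N,N'-(trans-cyclohexane-1,2-diyl)bis(N-hydroxy-2,2-diphenylacetamide) (12 mol%, antipode giving (S)-9), DMPU (20 mol%), 4 Å MS, 8 (1.3 equiv), toluene, 0 °C, 24 h; then DBU (20 mol%), rt, 2 h
Reagents that add atoms: cumene hydroperoxide, CC(C)(OO)c1ccccc1
Why: Proposed new method: phenol-directed Hf(IV)–bis-hydroxamic acid asymmetric epoxidation with in-flask 5-exo cycloetherification. The C2–OH of 7 (an sp2 analogue of a bishomoallylic alcohol, O–C=C–CH2–CH=C) exchanges onto the redox-inert d0 Hf centre beside the bound cumyl peroxide, so oxygen is delivered intramolecularly to one face of the only alkene inside the C2-symmetric ligand pocket to give (S)-epoxide 9. DBU then lets the same phenol oxygen open the epoxide at its secondary carbon (5-exo-tet, SN2, inversion), forming the O1–C2 bond and the (R) centre, while the silyl ether keeps the para oxygen out. The closest known reaction type is the Zr/Hf–bis-hydroxamic acid-catalysed asymmetric epoxidation of aliphatic homo- and bishomoallylic alcohols with cumene hydroperoxide.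

**Step 5**
Reactants: 10 1-[(2R)-4-(tert-butyldimethylsilyloxy)-6-hydroxy-2-(2-hydroxypropan-2-yl)-2,3-dihydro-1-benzofuran-7-yl]-3-methylbutan-1-one; 4 1-bromo-3-methylbut-2-ene (prenyl bromide)
Product: 13 (2R)-6-hydroxy-2-(2-hydroxypropan-2-yl)-7-(3-methylbutanoyl)-5,5-bis(3-methylbut-2-en-1-yl)-2,3-dihydro-1-benzofuran-4(5H)-one, via desilylated diphenol 11 (not isolated), via mono-C-prenyl phenol 12 (not isolated)
Conditions: NaOMe (4.5 equiv), MeOH, 0 °C, 30 min; then 4 (2.3 equiv), 0 °C → rt; 1 M HCl work-up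
Reagents that add atoms: prenyl bromide, CC(C)=CCBr
Why: Methoxide cleaves the electron-poor aryl silyl ether, and the resulting phenoxide is C-alkylated twice at its single free ring carbon in protic solvent; the second alkylation is an alkylative dearomatisation of the classical lupulone type giving the stable enolised triketone, with the remote stereocentre untouched.

**Compound list**
1 | phloroglucinol (benzene-1,3,5-triol) | Oc1cc(O)cc(O)c1 | starting material
2 | 3-methylbutanoyl chloride (isovaleryl chloride) | CC(C)CC(Cl)=O | starting material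
3 | 3-methyl-1-(2,4,6-trihydroxyphenyl)butan-1-one (phlorisovalerophenone) | CC(C)CC(=O)c1c(O)cc(O)cc1O | intermediate
4 | 1-bromo-3-methylbut-2-ene (prenyl bromide) | CC(C)=CCBr | starting material
5 | 3-methyl-1-[2,4,6-trihydroxy-3-(3-methylbut-2-en-1-yl)phenyl]butan-1-one | CC(C)CC(=O)c1c(O)cc(O)c(CC=C(C)C)c1O | intermediate
6 | tert-butyldimethylsilyl chloride | CC(C)(C)[Si](C)(C)Cl | starting material
7 | 1-[4-(tert-butyldimethylsilyloxy)-2,6-dihydroxy-3-(3-methylbut-2-en-1-yl)phenyl]-3-methylbutan-1-one | CC(C)CC(=O)c1c(O)cc(O[Si](C)(C)C(C)(C)C)c(CC=C(C)C)c1O | intermediate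
8 | cumene hydroperoxide | CC(C)(OO)c1ccccc1 | starting material
9 | 1-[4-(tert-butyldimethylsilyloxy)-3-{[(2S)-3,3-dimethyloxiran-2-yl]methyl}-2,6-dihydroxyphenyl]-3-methylbutan-1-one (formed in the flask in step 4) | CC(C)CC(=O)c1c(O)cc(O[Si](C)(C)C(C)(C)C)c(C[C@@H]2OC2(C)C)c1O | intermediate
10 | 1-[(2R)-4-(tert-butyldimethylsilyloxy)-6-hydroxy-2-(2-hydroxypropan-2-yl)-2,3-dihydro-1-benzofuran-7-yl]-3-methylbutan-1-one | CC(C)CC(=O)c1c(O)cc(O[Si](C)(C)C(C)(C)C)c2c1O[C@@H](C(C)(C)O)C2 | intermediate
11 | 1-[(2R)-4,6-dihydroxy-2-(2-hydroxypropan-2-yl)-2,3-dihydro-1-benzofuran-7-yl]-3-methylbutan-1-one (formed in the flask in step 5) | CC(C)CC(=O)c1c(O)cc(O)c2c1O[C@@H](C(C)(C)O)C2 | intermediate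
12 | 1-[(2R)-4,6-dihydroxy-2-(2-hydroxypropan-2-yl)-5-(3-methylbut-2-en-1-yl)-2,3-dihydro-1-benzofuran-7-yl]-3-methylbutan-1-one (formed in the flask in step 5) | CC(C)CC(=O)c1c(O)c(CC=C(C)C)c(O)c2c1O[C@@H](C(C)(C)O)C2 | intermediate
13 | (2R)-6-hydroxy-2-(2-hydroxypropan-2-yl)-7-(3-methylbutanoyl)-5,5-bis(3-methylbut-2-en-1-yl)-2,3-dihydro-1-benzofuran-4(5H)-one | CC(C)=CCC1(CC=C(C)C)C(=O)C2=C(O[C@@H](C(C)(C)O)C2)C(C(=O)CC(C)C)=C1O | target

**Totals**
Total step count: 5. Longest linear sequence: 5 steps (1 → 3 → 5 → 7 → 10 → 13).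

**Three steps most likely to fail**

Step 4 (the proposed new step). The risks are chelation of Hf by the hydroxy-ketone (slow turnover), an unknown level of induction, and Lewis-acid-induced 6-endo opening to a 3-hydroxychroman before the base is added. The fallback uses known chemistry only, sets out from 5 and comes back at 11. Benzylation of the para hydroxyl (BnBr, K2CO3, acetone) gives 1-[4-(benzyloxy)-2,6-dihydroxy-3-(3-methylbut-2-en-1-yl)phenyl]-3-methylbutan-1-one F3. Silylation of both remaining phenols (TBSOTf, 2,6-lutidine, CH2Cl2) gives 1-[4-(benzyloxy)-2,6-bis(tert-butyldimethylsilyloxy)-3-(3-methylbut-2-en-1-yl)phenyl]-3-methylbutan-1-one F4. Shi epoxidation with the L-fructose-derived (ent-Shi) ketone, Oxone and K2CO3 buffer in MeCN/DMM/H2O at 0 °C gives 1-[4-(benzyloxy)-2,6-bis(tert-butyldimethylsilyloxy)-3-{[(2S)-3,3-dimethyloxiran-2-yl]methyl}phenyl]-3-methylbutan-1-one F5. TBAF in THF removes both silyl groups, and the freed ketone-flanked phenoxide (the only oxygen next to the epoxide, the para oxygen being benzylated) closes 5-exo with inversion to 1-[(2R)-4-(benzyloxy)-6-hydroxy-2-(2-hydroxypropan-2-yl)-2,3-dihydro-1-benzofuran-7-yl]-3-methylbutan-1-one F6. Hydrogenolysis (H2, Pd/C, EtOAc) gives 11, which is taken into step 5 directly.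

Step 5 (dearomatising gem-diprenylation). The risks are O-prenylation and stopping at the mono-prenyl phenol 12. The fallback sets out from 10 and comes back at 13. TBAF in THF gives isolated 11. This is then prenylated twice under neutral Tsuji–Trost conditions (Pd(PPh3)4 5 mol%, tert-butyl 3-methylbut-2-en-1-yl carbonate 2.2 equiv, THF, rt). The soft π-prenyl-palladium electrophile is attacked at its less hindered terminus, and any O-allylation is reversible under Pd(0), so the doubly C-prenylated dearomatised product 13 accumulates. This fallback makes no new compound (F0).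

Step 2 (mono-C-prenylation). The risk is a mixture of mono-, di-, gem- and O-prenylated products with a modest yield of 5. The fallback sets out from 3 and comes back at 5. Selective O-allylation of the para hydroxyl (allyl bromide 1.0 equiv, K2CO3, acetone) gives 1-[2,6-dihydroxy-4-(prop-2-en-1-yloxy)phenyl]-3-methylbutan-1-one F1. Aromatic Claisen rearrangement (N,N-diethylaniline, 200 °C; both ortho positions are equivalent) gives 3-methyl-1-[2,4,6-trihydroxy-3-(prop-2-en-1-yl)phenyl]butan-1-one F2. Cross-metathesis with 2-methylbut-2-ene (Grubbs II 5 mol%, CH2Cl2, 40 °C) turns the allyl into the prenyl group and gives 5; here mono-substitution is fixed by the mono-O-allylation.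

**Further compounds**
F1 | step 2 | 1-[2,6-dihydroxy-4-(prop-2-en-1-yloxy)phenyl]-3-methylbutan-1-one | CC(C)CC(=O)c1c(O)cc(OCC=C)cc1O
F2 | step 2 | 3-methyl-1-[2,4,6-trihydroxy-3-(prop-2-en-1-yl)phenyl]butan-1-one | CC(C)CC(=O)c1c(O)cc(O)c(CC=C)c1O
F3 | step 4 | 1-[4-(benzyloxy)-2,6-dihydroxy-3-(3-methylbut-2-en-1-yl)phenyl]-3-methylbutan-1-one | CC(C)CC(=O)c1c(O)cc(OCc2ccccc2)c(CC=C(C)C)c1O
F4 | step 4 | 1-[4-(benzyloxy)-2,6-bis(tert-butyldimethylsilyloxy)-3-(3-methylbut-2-en-1-yl)phenyl]-3-methylbutan-1-one | CC(C)CC(=O)c1c(O[Si](C)(C)C(C)(C)C)cc(OCc2ccccc2)c(CC=C(C)C)c1O[Si](C)(C)C(C)(C)C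
F5 | step 4 | 1-[4-(benzyloxy)-2,6-bis(tert-butyldimethylsilyloxy)-3-{[(2S)-3,3-dimethyloxiran-2-yl]methyl}phenyl]-3-methylbutan-1-one | CC(C)CC(=O)c1c(O[Si](C)(C)C(C)(C)C)cc(OCc2ccccc2)c(C[C@@H]2OC2(C)C)c1O[Si](C)(C)C(C)(C)C
F6 | step 4 | 1-[(2R)-4-(benzyloxy)-6-hydroxy-2-(2-hydroxypropan-2-yl)-2,3-dihydro-1-benzofuran-7-yl]-3-methylbutan-1-one | CC(C)CC(=O)c1c(O)cc(OCc2ccccc2)c2c1O[C@@H](C(C)(C)O)C2
F0 | step 5 | none | none
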